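**Plan**

1. Retrosynthetic cuts: in each flavanone half the aryl ether bond O1–C8a and the bond C4–C4a of the pyranone ring (ring C) are cut. This leaves ring A as an aryl dihalide and the chain as a C2-symmetric 1,4-diaryl-2,3-divinylbutane-1,4-diol, which is then cut at C2–C3 and C2''–C3''.
2. Enabling feature: each C2–C3 bond links a 4-methoxybenzylic carbinol carbon to a carbon that carries the one-carbon branch C4, and the two pairs are joined through C3–C3''. Two [2,3]-Wittig shifts of benzylic carbanions onto the inner carbons of a (2Z,4Z)-hexa-2,4-diene-1,6-diyl bis(4-methoxybenzyl) ether leave exactly this pattern, each O–CH2–CH= unit ending as the vinyl group that becomes C4.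
3. Forward order: the chain is built first (diene diol plus two stannylated benzyl units, then the double shift). Both aryl ethers O1–C8a follow, then both rings C are closed at C4–C4a by 6-exo Heck reaction, the exocyclic methylenes are cleaved to the C4 ketones, the benzyl ethers are removed and one 7-hydroxyl is methylated.
4. Stereochemistry: C2 and C2'' come from a chiral bis(oxazoline)–lithium complex in the double shift. C3 and C3'' come from the (Z) alkenes (syn pairs, which become 2,3-cis because O-arylation retains C2). The last step desymmetrises a C2-symmetric tetraphenol, so either 7-hydroxyl gives the same product.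

Key step: step 5

The enantiomer of the bis(oxazoline) ligand that leads to the (S) carbinols is assigned by a trial on a mono-ether.

**Step 1**
Reactants: 1 hexa-2,4-diyne-1,6-diol
Product: 2 (2Z,4Z)-hexa-2,4-diene-1,6-diol
Conditions: Zn dust activated with Cu(OAc)2 and AgNO3, MeOH/H2O 1:1, 45 °C
Reagents that add atoms: none
Why: Semi-reduction with activated zinc in aqueous methanol, a standard cis-selective reduction of conjugated diynes flanked by propargylic oxygen, should stop at the (Z,Z)-diene because alkenes are not reduced under these conditions.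

**Step 2**
Reactants: 3 4-methoxybenzaldehyde; 4 tributyltin hydride
Product: 6 (4-methoxyphenyl)(tributylstannyl)methanol (racemic), via tributylstannyllithium 5 (not isolated)
Conditions: 4, LiN(i-Pr)2, THF, 0 °C; then 3, −78 °C; aq NH4Cl at −78 °C; crude product used at once
Reagents that add atoms: none
Why: Addition of the stannyl anion to the aldehyde carbonyl (first stage of the Still synthesis of α-alkoxystannanes) should give the racemic α-hydroxystannane, which is quenched cold and carried on crude because it reverts to aldehyde on warming with base.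

**Step 3**
Reactants: 6 (4-methoxyphenyl)(tributylstannyl)methanol
Product: 7 (4-methoxyphenyl)(tributylstannyl)methyl 2,2,2-trichloroacetimidate (racemic)
Conditions: Cl3CCN (1.5 equiv), DBU (10 mol%), CH2Cl2, 0 °C; short filtration through Et3N-treated silica; used directly
Reagents that add atoms: trichloroacetonitrile, N#CC(Cl)(Cl)Cl
Why: Base-catalysed addition of an alcohol to trichloroacetonitrile (standard trichloroacetimidate formation) needs only catalytic amidine base, so the stannyl carbinol is not held as a stoichiometric alkoxide that could expel the stannyl anion.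

**Step 4**
Reactants: 2 (2Z,4Z)-hexa-2,4-diene-1,6-diol; 7 (4-methoxyphenyl)(tributylstannyl)methyl 2,2,2-trichloroacetimidate (2.4 equiv)
Product: 8 (2Z,4Z)-1,6-bis[(4-methoxyphenyl)(tributylstannyl)methoxy]hexa-2,4-diene (mixture of epimers at the two tin-bearing carbons)
Conditions: (±)-camphor-10-sulfonic acid (10 mol%), 4 Å molecular sieves, CH2Cl2/Et2O, −40 → 0 °C
Reagents that add atoms: none
Why: Acid-catalysed trichloroacetimidate etherification, the reaction used to put on 4-methoxybenzyl ethers: the 4-methoxybenzylic imidate ionises under mild Brønsted acid and each primary hydroxyl of 2 captures the cation, so the diene acts only as a nucleophile and keeps its (Z,Z) geometry, while the tin-bearing carbons form without stereocontrol, which step 5 does not require.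

**Step 5**
Reactants: 8 (2Z,4Z)-1,6-bis[(4-methoxyphenyl)(tributylstannyl)methoxy]hexa-2,4-diene
Product: 11 (1S,2S,3S,4S)-2,3-diethenyl-1,4-bis(4-methoxyphenyl)butane-1,4-diol, via dilithiated bis-ether 9 (not isolated), via half-rearranged lithium alkoxide 10 (not isolated)
Conditions: n-BuLi (2.4 equiv) premixed with C2-symmetric 2,2'-(pentane-3,3-diyl)bis(4-isopropyl-4,5-dihydro-1,3-oxazole) (2.6 equiv, enantiomer giving (1S,2S,3S,4S)-11), toluene, −78 °C; 8 added; −78 → −40 °C; aq NH4Cl
Reagents that add atoms: none
Why: Proposed new method: n-BuLi cleaves each benzylic C–Sn bond (tin–lithium exchange, so metalation cannot stray to the dienylic CH2 groups), and each bis(oxazoline)-bound α-alkoxybenzyllithium then undergoes a [2,3]-sigmatropic shift through a five-membered envelope transition state in which the carbanion carbon bonds to the near diene carbon (C3 or C3'') while the O–CH2 bond breaks, leaving a lithium alkoxide on C2 and a vinyl group; the first shift leaves the second allyl ether intact, so the second shift forms C2''–C3'' on the neighbouring carbon. The closest known reactions are the Wittig–Still rearrangement of stannylmethyl allyl ethers and the bis(oxazoline)/alkyllithium-mediated asymmetric [2,3]-Wittig rearrangement of (Z)-allyl benzyl ethers; new here are the generation of the ligand-bound benzylic lithium by exchange and its use twice on one dienyl bis-ether. No ring is closed. C2 and C2'' are set by the ligand, which is expected to favour one configuration of the configurationally labile benzylic lithium (the shift going with inversion at the lithium-bearing carbon), and C3 and C3'' follow from the (Z) alkene geometry, which places the aryl group exo in the envelope and gives the syn arrangement of hydroxyl and neighbouring branch. The step needs site selectivity (secured by tin), [2,3] over [1,2] shift (low temperature, concerted six-electron path) and the same sense of induction at both ends (one ligand enantiomer at both lithium centres); events of the wrong sense should end mainly in the separable meso diastereomer, so the C2-symmetric diol should be enriched in one enantiomer.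

**Step 6**
Reactants: 12 5-iodobenzene-1,3-diol
Product: 13 1,3-bis(benzyloxy)-5-iodobenzene
Conditions: BnBr (2.3 equiv), K2CO3, DMF, rt
Reagents that add atoms: benzyl bromide, BrCc1ccccc1
Why: Williamson ether synthesis on both phenolic hydroxyls.

**Step 7**
Reactants: 13 1,3-bis(benzyloxy)-5-iodobenzene
Product: 14 1,5-bis(benzyloxy)-2-bromo-3-iodobenzene
Conditions: NBS (1.05 equiv), MeCN, 0 °C → rt, dark
Reagents that add atoms: N-bromosuccinimide, O=C1CCC(=O)N1Br
Why: Electrophilic aromatic bromination should go to the position next to iodine, which is para to one benzyloxy group and ortho to the other and less hindered than the position between the two ethers, as is usual for 5-substituted resorcinol diethers.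

**Step 8**
Reactants: 11 (1S,2S,3S,4S)-2,3-diethenyl-1,4-bis(4-methoxyphenyl)butane-1,4-diol; 14 1,5-bis(benzyloxy)-2-bromo-3-iodobenzene (3 equiv)
Product: 15 (1S,2S,3S,4S)-1,4-bis[3,5-bis(benzyloxy)-2-bromophenoxy]-2,3-diethenyl-1,4-bis(4-methoxyphenyl)butane
Conditions: CuI (20 mol%), 3,4,7,8-tetramethyl-1,10-phenanthroline (40 mol%), Cs2CO3 (4 equiv), 4 Å molecular sieves, toluene, 110 °C
Reagents that add atoms: none
Why: Ullmann-type copper-catalysed C–O coupling of a secondary alcohol with an aryl iodide: the C–I bond should react in preference to the flanked C–Br bond, and C2 and C2'' keep their configuration because only the O–H bonds are engaged.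

**Step 9**
Reactants: 15 (1S,2S,3S,4S)-1,4-bis[3,5-bis(benzyloxy)-2-bromophenoxy]-2,3-diethenyl-1,4-bis(4-methoxyphenyl)butane
Product: 16 (2S,2'S,3R,3'R)-5,5',7,7'-tetrakis(benzyloxy)-2,2'-bis(4-methoxyphenyl)-4,4'-dimethylidene-3,3'-bichromane (2,3-cis in both rings)
Conditions: Pd(OAc)2 (10 mol%), P(t-Bu)3·HBF4 (20 mol%), Cy2NMe (4 equiv), 1,4-dioxane, 80 °C
Reagents that add atoms: none
Why: Twofold intramolecular Heck reaction in the 6-exo-trig mode: each arylpalladium bromide adds to the internal carbon of the vinyl group on the neighbouring carbon, closing the ring O1–C2–C3–C4–C4a–C8a, and β-hydride elimination of the C4 hydrogen leaves the exocyclic methylene, the bulky phosphine and amine base serving to restart the catalyst quickly so that the alkene does not migrate into the ring and C3 is untouched.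

**Step 10**
Reactants: 16 (2S,2'S,3R,3'R)-5,5',7,7'-tetrakis(benzyloxy)-2,2'-bis(4-methoxyphenyl)-4,4'-dimethylidene-3,3'-bichromane
Product: 17 (2S,2'S,3S,3'S)-5,5',7,7'-tetrakis(benzyloxy)-2,2'-bis(4-methoxyphenyl)-[3,3'-bichromane]-4,4'-dione
Conditions: OsO4 (5 mol%), NaIO4 (8 equiv), 2,6-lutidine (4 equiv), 1,4-dioxane/H2O 3:1, rt
Reagents that add atoms: sodium periodate NaIO4, [Na+].[O-]I(=O)(=O)=O (the ketone oxygen is passed on by the OsO4 catalyst)
Why: Lemieux–Johnson oxidation (OsO4 dihydroxylation followed by NaIO4 glycol cleavage, buffered with 2,6-lutidine) should cleave each electron-rich 1,1-disubstituted alkene to the C4 ketone under near-neutral conditions that spare the oxygenated arenes and the epimerisable C3 centres.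

**Step 11**
Reactants: 17 (2S,2'S,3S,3'S)-5,5',7,7'-tetrakis(benzyloxy)-2,2'-bis(4-methoxyphenyl)-[3,3'-bichromane]-4,4'-dione
Product: 18 (2S,2'S,3S,3'S)-5,5',7,7'-tetrahydroxy-2,2'-bis(4-methoxyphenyl)-[3,3'-bichromane]-4,4'-dione
Conditions: H2 (1 atm), 10% Pd/C, EtOAc/THF, rt
Reagents that add atoms: none
Why: Heterogeneous catalytic hydrogenolysis removes the four aryl benzyl ethers under neutral conditions, under which the aryl ketones and the cyclic C2–O bonds of flavanones are normally retained and the 2,3-cis centres cannot epimerise.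

**Step 12**
Reactants: 18 (2S,2'S,3S,3'S)-5,5',7,7'-tetrahydroxy-2,2'-bis(4-methoxyphenyl)-[3,3'-bichromane]-4,4'-dione
Product: 19 (2S,2'S,3S,3'S)-5,5',7-trihydroxy-7'-methoxy-2,2'-bis(4-methoxyphenyl)-[3,3'-bichromane]-4,4'-dione (CNP0184936.4)
Conditions: TMSCHN2 (0.6 equiv), MeOH/toluene 1:4, 0 °C; unreacted 18 recovered and resubmitted
Reagents that add atoms: (trimethylsilyl)diazomethane, C[Si](C)(C)C=[N+]=[N-]
Why: O-Methylation of a phenol by a diazoalkane (TMSCHN2 activated by methanol) takes the acidic 7-hydroxyl and leaves the hydrogen-bonded 5-hydroxyls, and because 18 is C2-symmetric either 7-hydroxyl gives 19, the substoichiometric charge keeping double methylation low.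

**Compound list**

1 | hexa-2,4-diyne-1,6-diol | OCC#CC#CCO | starting material
2 | (2Z,4Z)-hexa-2,4-diene-1,6-diol | OC/C=C\C=C/CO | intermediate
3 | 4-methoxybenzaldehyde | COc1ccc(C=O)cc1 | starting material
4 | tributyltin hydride | CCCC[SnH](CCCC)CCCC | starting material
5 | tributylstannyllithium | [Li][Sn](CCCC)(CCCC)CCCC | intermediate
6 | (4-methoxyphenyl)(tributylstannyl)methanol (racemic) | COc1ccc(C(O)[Sn](CCCC)(CCCC)CCCC)cc1 | intermediate
7 | (4-methoxyphenyl)(tributylstannyl)methyl 2,2,2-trichloroacetimidate (racemic) | COc1ccc(C(OC(=N)C(Cl)(Cl)Cl)[Sn](CCCC)(CCCC)CCCC)cc1 | intermediate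
8 | (2Z,4Z)-1,6-bis[(4-methoxyphenyl)(tributylstannyl)methoxy]hexa-2,4-diene (mixture of epimers at the tin-bearing carbons) | COc1ccc(C(OC/C=C\C=C/COC(c2ccc(OC)cc2)[Sn](CCCC)(CCCC)CCCC)[Sn](CCCC)(CCCC)CCCC)cc1 | intermediate
9 | (2Z,4Z)-1,6-bis[lithio(4-methoxyphenyl)methoxy]hexa-2,4-diene (dilithiated bis-ether; ligands on lithium omitted) | COc1ccc(C([Li])OC/C=C\C=C/COC([Li])c2ccc(OC)cc2)cc1 | intermediate
10 | lithium (1S,2S,3Z)-2-ethenyl-5-[lithio(4-methoxyphenyl)methoxy]-1-(4-methoxyphenyl)pent-3-en-1-olate (half-rearranged lithium alkoxide) | COc1ccc([C@@H](O[Li])[C@@H](C=C)/C=C\COC([Li])c2ccc(OC)cc2)cc1 | intermediate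
11 | (1S,2S,3S,4S)-2,3-diethenyl-1,4-bis(4-methoxyphenyl)butane-1,4-diol | COc1ccc([C@@H](O)[C@@H](C=C)[C@H](C=C)[C@H](O)c2ccc(OC)cc2)cc1 | intermediate
12 | 5-iodobenzene-1,3-diol | Oc1cc(O)cc(I)c1 | starting material
13 | 1,3-bis(benzyloxy)-5-iodobenzene | Ic1cc(OCc2ccccc2)cc(OCc2ccccc2)c1 | intermediate
14 | 1,5-bis(benzyloxy)-2-bromo-3-iodobenzene | Brc1c(I)cc(OCc2ccccc2)cc1OCc1ccccc1 | intermediate
15 | (1S,2S,3S,4S)-1,4-bis[3,5-bis(benzyloxy)-2-bromophenoxy]-2,3-diethenyl-1,4-bis(4-methoxyphenyl)butane | COc1ccc([C@@H](Oc2cc(OCc3ccccc3)cc(OCc3ccccc3)c2Br)[C@@H](C=C)[C@H](C=C)[C@H](Oc2cc(OCc3ccccc3)cc(OCc3ccccc3)c2Br)c2ccc(OC)cc2)cc1 | intermediate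
16 | (2S,2'S,3R,3'R)-5,5',7,7'-tetrakis(benzyloxy)-2,2'-bis(4-methoxyphenyl)-4,4'-dimethylidene-3,3'-bichromane | COc1ccc([C@H]2Oc3cc(OCc4ccccc4)cc(OCc4ccccc4)c3C(=C)[C@H]2[C@@H]2C(=C)c3c(OCc4ccccc4)cc(OCc4ccccc4)cc3O[C@@H]2c2ccc(OC)cc2)cc1 | intermediate
17 | (2S,2'S,3S,3'S)-5,5',7,7'-tetrakis(benzyloxy)-2,2'-bis(4-methoxyphenyl)-[3,3'-bichromane]-4,4'-dione | COc1ccc([C@H]2Oc3cc(OCc4ccccc4)cc(OCc4ccccc4)c3C(=O)[C@H]2[C@@H]2C(=O)c3c(OCc4ccccc4)cc(OCc4ccccc4)cc3O[C@@H]2c2ccc(OC)cc2)cc1 | intermediate
18 | (2S,2'S,3S,3'S)-5,5',7,7'-tetrahydroxy-2,2'-bis(4-methoxyphenyl)-[3,3'-bichromane]-4,4'-dione | COc1ccc([C@H]2Oc3cc(O)cc(O)c3C(=O)[C@H]2[C@@H]2C(=O)c3c(O)cc(O)cc3O[C@@H]2c2ccc(OC)cc2)cc1 | intermediate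
19 | (2S,2'S,3S,3'S)-5,5',7-trihydroxy-7'-methoxy-2,2'-bis(4-methoxyphenyl)-[3,3'-bichromane]-4,4'-dione (CNP0184936.4) | COc1ccc([C@H]2Oc3cc(O)cc(O)c3C(=O)[C@H]2[C@@H]2C(=O)c3c(O)cc(OC)cc3O[C@@H]2c2ccc(OC)cc2)cc1 | target

**Step count and risks**

Total step count: 12. Longest linear sequence: 9 steps (3 → 6 → 7 → 8 → 11 → 15 → 16 → 17 → 18 → 19; steps 2, 3, 4, 5, 8, 9, 10, 11, 12).

Steps most likely to fail:

1. Step 5 (the step that carries the new method). Two processes can defeat it. The [2,3]-shift may outrun epimerisation of the benzylic lithium, so that the ligand exerts no control. The branch formed in the first shift may also steer the second shift to the opposite alkene face, which leads into the meso series. A competing [1,2]-shift is a lesser risk.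
   Fallback, from 3 back to 11, by known chemistry that fixes the relative configuration of all four centres in a cis-fused bis-lactone and the absolute configuration by resolution. Aldehyde 3 is condensed with malonic acid (pyridine, piperidine, Doebner–Knoevenagel) to (E)-4-methoxycinnamic acid F1. Oxidative dimerisation of the cinnamic acid with Tl(OCOCF3)3 and BF3·OEt2 in CF3CO2H/CH2Cl2, a known route from 4-alkoxycinnamic acids to lignan bis-lactones, should give the racemic cis-fused exo,exo-diaryl bis-lactone 4,8-bis(4-methoxyphenyl)-3,7-dioxabicyclo[3.3.0]octane-2,6-dione F2, whose stereocentres already stand as in 11. i-Bu2AlH (CH2Cl2, −78 °C) reduces it to the bis-lactol F3, and twofold Wittig methylenation (Ph3P=CH2 from Ph3PCH3Br and KOt-Bu, THF) opens both lactols to the racemic divinyl diol F4. This is esterified with (S)-2-methoxy-2-phenylacetic acid (DCC, DMAP) and the diastereomeric diesters are separated to give the bis[(S)-2-methoxy-2-phenylacetate] of the (1S,2S,3S,4S) diol F5; LiOH hydrolysis returns 11.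

2. Step 4. The stannyl imidate may ionise and then rearrange to the N-benzylic trichloroacetamide or lose tin under acid instead of being captured by the diol.
   Fallback, from 1 and 6 back to 8, with the roles of the partners reversed and the unsaturation kept at the alkyne level. Diyne diol 1 is converted (Cl3CCN, DBU cat.) into hexa-2,4-diyne-1,6-diyl bis(2,2,2-trichloroacetimidate) F6. F6 alkylates the hydroxyl of 6 under TfOH catalysis (the known alkoxide-free O-alkylation of α-hydroxystannanes by imidates, in which the tin-bearing carbon is never cationic) to give 1,6-bis[(4-methoxyphenyl)(tributylstannyl)methoxy]hexa-2,4-diyne F7. Semi-reduction with activated zinc as in step 1 then gives 8.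

3. Step 8. The second arylation may stall at the hindered secondary benzylic alkoxide, and the aryl iodide may be consumed by reduction.
   Fallback, from 14 and 11 back to 15, by metal-free arylation with a diaryliodonium salt. Aryl iodide 14 is oxidised (mCPBA, TsOH·H2O, CH2Cl2) and coupled in the same flask with 1,3,5-trimethoxybenzene to [3,5-bis(benzyloxy)-2-bromophenyl](2,4,6-trimethoxyphenyl)iodonium 4-methylbenzenesulfonate F8. The dialkoxide of 11 (NaH, toluene, rt) is then arylated by F8, the trimethoxyphenyl group staying on iodine, which should give 15 with retention at the carbinol carbons.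

**Further compounds**

F1 | step 5 | (E)-4-methoxycinnamic acid | COc1ccc(/C=C/C(=O)O)cc1
F2 | step 5 | 4,8-bis(4-methoxyphenyl)-3,7-dioxabicyclo[3.3.0]octane-2,6-dione (racemic; the (1S,4S,5S,8S) enantiomer is drawn) | COc1ccc(cc1)[C@H]2OC(=O)[C@H]3[C@@H]2C(=O)O[C@@H]3c1ccc(OC)cc1
F3 | step 5 | 4,8-bis(4-methoxyphenyl)-3,7-dioxabicyclo[3.3.0]octane-2,6-diol (racemic, mixture of anomers; one enantiomer drawn) | COc1ccc(cc1)[C@H]2OC(O)[C@H]3[C@@H]2C(O)O[C@@H]3c1ccc(OC)cc1
F4 | step 5 | 2,3-diethenyl-1,4-bis(4-methoxyphenyl)butane-1,4-diol (racemic, relative configuration of 11; one enantiomer drawn) | COc1ccc([C@@H](O)[C@@H](C=C)[C@H](C=C)[C@H](O)c2ccc(OC)cc2)cc1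
F5 | step 5 | (1S,2S,3S,4S)-2,3-diethenyl-1,4-bis(4-methoxyphenyl)butane-1,4-diyl bis[(S)-2-methoxy-2-phenylacetate] | COc1ccc([C@@H](OC(=O)[C@@H](OC)c2ccccc2)[C@@H](C=C)[C@H](C=C)[C@H](OC(=O)[C@@H](OC)c2ccccc2)c2ccc(OC)cc2)cc1
F6 | step 4 | hexa-2,4-diyne-1,6-diyl bis(2,2,2-trichloroacetimidate) | ClC(Cl)(Cl)C(=N)OCC#CC#CCOC(=N)C(Cl)(Cl)Cl
F7 | step 4 | 1,6-bis[(4-methoxyphenyl)(tributylstannyl)methoxy]hexa-2,4-diyne (mixture of epimers) | COc1ccc(C(OCC#CC#CCOC(c2ccc(OC)cc2)[Sn](CCCC)(CCCC)CCCC)[Sn](CCCC)(CCCC)CCCC)cc1
F8 | step 8 | [3,5-bis(benzyloxy)-2-bromophenyl](2,4,6-trimethoxyphenyl)iodonium 4-methylbenzenesulfonate | COc1cc(OC)c([I+]c2cc(OCc3ccccc3)cc(OCc3ccccc3)c2Br)c(OC)c1.Cc1ccc(cc1)S(=O)(=O)[O-]
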